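## Retrosynthetic overview

- The only stereocentre (C5 of the butenolide, R) is set last-but-one by organocatalytic enantioselective proton-transfer isomerisation of an achiral β,γ-unsaturated butenolide, followed by desilylation.
- That butenolide comes from C5–H oxidation of a 2,3-disubstituted furan, which serves as a latent, achiral butenolide.
- The furan and the (Z)-trisubstituted allylic alcohol are assembled in one flask from three pieces: a homoallyl Grignard reagent, propargyl alcohol and a furfuryl bromide (the proposed new step).
- The (E)-homoallyl bromide comes from dihydro-β-ionone by methyl ketone → alkyne conversion, Zr-catalysed carboalumination and oxirane opening.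
- Rings: the cyclohexene and the furan are bought; no ring is made by cyclisation, and the butenolide is unmasked from the furan in step 8.

Assumption: which pseudo-enantiomeric cinchona catalyst gives the (R)-lactone on this substrate is fixed in a pilot run; the route is written for the one that protonates the C5 Si face.

## Route

Step 1
Reactants: 1, dihydro-β-ionone [4-(2,6,6-trimethylcyclohex-1-en-1-yl)butan-2-one]
Product: 2, 2-(but-3-yn-1-yl)-1,3,3-trimethylcyclohex-1-ene
Conditions: LDA (1.05 eq), THF, −78 °C; ClP(O)(OEt)2, −78 °C → rt; then LDA (2.3 eq), −78 °C → rt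
Reagents that add atoms: none
Why: The kinetic methyl-side enolate is trapped as its enol phosphate, which LDA eliminates to the terminal alkyne (Negishi methyl ketone → alkyne protocol); the tetrasubstituted ring alkene is inert.

Step 2
Reactants: 2; 3, ethylene oxide (oxirane)
Product: 4, (3E)-4-methyl-6-(2,6,6-trimethylcyclohex-1-en-1-yl)hex-3-en-1-ol
Conditions: Me3Al (2 eq), Cp2ZrCl2 (0.25 eq), CH2Cl2, rt; then n-BuLi, THF, −30 °C; oxirane, −30 °C → rt
Reagents that add atoms: trimethylaluminium, C[Al](C)C (the vinylic methyl); oxirane, C1CO1 (reactant 3)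
Why: Zr-catalysed syn-methylalumination (Negishi carboalumination) puts Me on the internal and Al on the terminal alkyne carbon, and the derived alkenylalanate opens oxirane with retention, giving the E-trisubstituted alkene.

Step 3
Reactants: 4
Product: 5, 2-[(3E)-6-bromo-3-methylhex-3-en-1-yl]-1,3,3-trimethylcyclohex-1-ene
Conditions: CBr4, PPh3, CH2Cl2, 0 °C
Reagents that add atoms: carbon tetrabromide, BrC(Br)(Br)Br
Why: Appel bromination is an SN2 displacement at the primary homoallylic carbinol, so neither alkene is touched and no allylic transposition is possible.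

Step 4
Reactants: 6, methyl 2-methylfuran-3-carboxylate
Product: 7, methyl 2-(bromomethyl)furan-3-carboxylate
Conditions: NBS (1.05 eq), AIBN (5 mol %), PhCF3, 85 °C
Reagents that add atoms: N-bromosuccinimide, O=C1CCC(=O)N1Br
Why: Wohl–Ziegler radical bromination occurs at the furylic methyl group; the 3-ester deactivates the ring towards electrophilic bromination and makes the furfuryl bromide isolable.

Step 5
Reactants: 5; 8, propargyl alcohol (prop-2-yn-1-ol); 7
Product: 9, methyl 2-[(2Z,6E)-3-(hydroxymethyl)-7-methyl-9-(2,6,6-trimethylcyclohex-1-en-1-yl)nona-2,6-dien-1-yl]furan-3-carboxylate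
Conditions: 5, Mg, THF, rt (→ RMgBr, 1.3 eq); add to ClMgOCH2C≡CH (from 8 + i-PrMgCl, 1.0 eq, −20 °C) and CuI (15 mol %), Et2O–THF, −10 °C → rt; then 7 (1.5 eq), −30 → 0 °C; aq NH4Cl
Reagents that add atoms: none (all product atoms come from 5, 7 and 8)
Why: Proposed new method: a one-flask three-component union in which Cu-catalysed, alkoxide-directed anti-carbomagnesiation of propargyl alcohol puts the homoallyl group on C2 and Mg on C3 cis to CH2O (five-membered magnesium alkoxide chelate, hence the Z-alkene), and the resulting alkenyl-Mg/Cu species displaces the benzylic-type bromide of 7 by Cu-catalysed SN2 coupling with retention of geometry, faster than it adds to the conjugated furoate ester; the closest known chemistry is Cu-catalysed carbomagnesiation of propargylic alcohols trapped with I2, CO2 or allyl halides, and Cu-catalysed alkenyl Grignard–benzyl halide coupling, but capture of this chelate by an ester-bearing heteroaryl-methyl bromide has not been shown.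

Step 6
Reactants: 9
Product: 10, {2-[(2Z,6E)-3-(hydroxymethyl)-7-methyl-9-(2,6,6-trimethylcyclohex-1-en-1-yl)nona-2,6-dien-1-yl]furan-3-yl}methanol
Conditions: DIBAL-H (3.5 eq), CH2Cl2, −78 → 0 °C; Rochelle salt work-up
Reagents that add atoms: none
Why: Hydride reduction of the heteroaryl ester gives the primary alcohol; the furan and the three alkenes are inert to DIBAL-H.

Step 7
Reactants: 10
Product: 11, 3-{[(tert-butyldimethylsilyl)oxy]methyl}-2-[(2Z,6E)-3-{[(tert-butyldimethylsilyl)oxy]methyl}-7-methyl-9-(2,6,6-trimethylcyclohex-1-en-1-yl)nona-2,6-dien-1-yl]furan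
Conditions: TBSCl (2.4 eq), imidazole, DMF, rt
Reagents that add atoms: tert-butyldimethylsilyl chloride, CC(C)(C)[Si](C)(C)Cl
Why: Silylation of both primary alcohols stops the furan-CH2OH from translactonising onto the enol lactone made in step 8 and keeps the proton-transfer step free of protic groups.

Step 8
Reactants: 11
Product: 12, 4-{[(tert-butyldimethylsilyl)oxy]methyl}-5-[(2Z,6E)-3-{[(tert-butyldimethylsilyl)oxy]methyl}-7-methyl-9-(2,6,6-trimethylcyclohex-1-en-1-yl)nona-2,6-dien-1-yl]furan-2(3H)-one (β,γ-unsaturated butenolide, achiral)
Conditions: [Ir(OMe)(cod)]2 (1.5 mol %), dtbpy (3 mol %), B2pin2 (0.6 eq), THF, rt → 40 °C; then 30% H2O2, pH 7 phosphate buffer, THF, 0 °C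
Reagents that add atoms: hydrogen peroxide, OO (the carbonyl oxygen); B2pin2 is transient
Why: Ir-catalysed C–H borylation takes the only unhindered furan α-C–H (C5; C4 is flanked by CH2OTBS), and neutral peroxide oxidation of the C–B bond gives the 2-hydroxyfuran, which ketonises by kinetic α-protonation to the enol lactone without touching the alkenes or silyl ethers (any conjugated racemic tautomer is removed by chromatography).

Step 9
Reactants: 12
Product: 13, (5R)-4-{[(tert-butyldimethylsilyl)oxy]methyl}-5-[(2Z,6E)-3-{[(tert-butyldimethylsilyl)oxy]methyl}-7-methyl-9-(2,6,6-trimethylcyclohex-1-en-1-yl)nona-2,6-dien-1-yl]furan-2(5H)-one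
Conditions: 6'-OH cinchona catalyst [9-O-(9-phenanthryl)cupreidine or its cupreine pseudo-enantiomer, 5 mol %], CH2Cl2, −20 °C
Reagents that add atoms: none
Why: This is an organocatalytic asymmetric olefin isomerisation by proton-transfer catalysis: the quinuclidine removes a C3 proton, and the chiral ammonium dienolate ion pair, oriented by the 6'-OH hydrogen bond, is reprotonated on the Si face of C5 to give the (R) centre in the more stable, kinetically less acidic conjugated butenolide.

Step 10
Reactants: 13
Product: 14, (6Z)-neomanoalide [(5R)-4-(hydroxymethyl)-5-[(2Z,6E)-3-(hydroxymethyl)-7-methyl-9-(2,6,6-trimethylcyclohex-1-en-1-yl)nona-2,6-dien-1-yl]furan-2(5H)-one]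
Conditions: HF·pyridine, pyridine, THF, 0 °C → rt
Reagents that add atoms: none
Why: Buffered, mildly acidic fluoride desilylation frees both primary alcohols without the basic conditions (e.g. unbuffered TBAF) that would epimerise the γ-stereocentre.

## Compound list

1 | dihydro-β-ionone | CC(=O)CCC1=C(C)CCCC1(C)C | starting material
2 | 2-(but-3-yn-1-yl)-1,3,3-trimethylcyclohex-1-ene | C#CCCC1=C(C)CCCC1(C)C | intermediate
3 | ethylene oxide | C1CO1 | starting material
4 | (3E)-4-methyl-6-(2,6,6-trimethylcyclohex-1-en-1-yl)hex-3-en-1-ol | CC1=C(CC/C(C)=C/CCO)C(C)(C)CCC1 | intermediate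
5 | 2-[(3E)-6-bromo-3-methylhex-3-en-1-yl]-1,3,3-trimethylcyclohex-1-ene | CC1=C(CC/C(C)=C/CCBr)C(C)(C)CCC1 | intermediate
6 | methyl 2-methylfuran-3-carboxylate | COC(=O)c1ccoc1C | starting material
7 | methyl 2-(bromomethyl)furan-3-carboxylate | COC(=O)c1ccoc1CBr | intermediate
8 | propargyl alcohol | C#CCO | starting material
9 | methyl 2-[(2Z,6E)-3-(hydroxymethyl)-7-methyl-9-(2,6,6-trimethylcyclohex-1-en-1-yl)nona-2,6-dien-1-yl]furan-3-carboxylate | CC1=C(CC/C(C)=C/CC/C(=C/Cc2occc2C(=O)OC)CO)C(C)(C)CCC1 | intermediate
10 | furan diol from ester reduction of 9 | CC1=C(CC/C(C)=C/CC/C(=C/Cc2occc2CO)CO)C(C)(C)CCC1 | intermediate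
11 | bis-TBS ether of 10 | CC1=C(CC/C(C)=C/CC/C(=C/Cc2occc2CO[Si](C)(C)C(C)(C)C)CO[Si](C)(C)C(C)(C)C)C(C)(C)CCC1 | intermediate
12 | bis-TBS β,γ-unsaturated butenolide [furan-2(3H)-one], achiral | CC1=C(CC/C(C)=C/CC/C(=C/CC2=C(CO[Si](C)(C)C(C)(C)C)CC(=O)O2)CO[Si](C)(C)C(C)(C)C)C(C)(C)CCC1 | intermediate
13 | (5R)-bis-TBS α,β-unsaturated butenolide [furan-2(5H)-one] | CC1=C(CC/C(C)=C/CC/C(=C/C[C@H]2OC(=O)C=C2CO[Si](C)(C)C(C)(C)C)CO[Si](C)(C)C(C)(C)C)C(C)(C)CCC1 | intermediate
14 | (6Z)-neomanoalide | CC1=C(CC/C(C)=C/CC/C(=C/C[C@H]2OC(=O)C=C2CO)CO)C(C)(C)CCC1 | target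

## Step count and risks

Total steps: 10. Longest linear sequence: 9 (steps 1–3 and 5–10, from dihydro-β-ionone); step 4 is a one-step side branch.

Steps most likely to fail:

1. **Step 5 (proposed new three-component coupling).** The chelated alkenylmagnesium may alkylate sluggishly or attack the ester. Fallback (known chemistry): quench the carbomagnesiation with I2 to give the (Z)-3-iodo-2-alkylprop-2-en-1-ol, an established trap for this intermediate. Then join it to the furfurylzinc bromide made from 7 (Zn, LiCl) by Pd-catalysed Negishi coupling, which gives 9 with the same geometry at the cost of one extra step.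

2. **Step 8 (furan C–H borylation/oxidation).** Protodeboronation of the 2-furyl boronate, or ketonisation to the racemic conjugated tautomer, would cut the supply of pure 12. Fallback: replace C–H activation by a pre-installed handle. Brominate 6 at C5 before step 4, carry the C–Br bond through steps 5–7, then do Br/Li exchange (t-BuLi, −78 °C), B(OMe)3 and H2O2. Pure β,γ-tautomer is regenerated by kinetic protonation (AcOH, −78 °C) of the lithium dienolate.

3. **Step 9 (asymmetric proton-transfer isomerisation).** The tetrasubstituted enol lactone is more hindered than simple γ-alkyl substrates, so ee or conversion may be low. Fallback: set the stereocentre by metal-free enantioselective ketone reduction instead of proton transfer. Photo-oxygenate furan 11 (1O2, i-Pr2NEt, −78 °C) to the 5-hydroxy-5-alkylbutenolide, the ring form of the (Z)-4-oxo-2-enoic acid. Methylate it (TMSCHN2) and reduce the ketone with an oxazaborolidine (CBS) catalyst and catecholborane; the (R)-carbinol lactonises to 13.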